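The earlier runs and the new flask stem from a simulated flask for substances that don't exist; scatter was added.

On Saturday's flask the substrate at 2.50 h reads 0.2%, less than the scatter of one reading, 0.3 percentage points, so you should ask whether the flask has stopped and what its end is worth.

- Saturday's: substrate 0.035 M; the very flask that is asked about, followed so far
- flask: substrate 0.035 M; time 8.0 h

Saturday's run (percent of the substrate charged)

| time / h | substrate / % | target / % | isomer of the product / % | side product / % |
|---|---|---|---|---|
| 0.333 | 19.4 | 18.5 | 30.3 | 10.2 |
| 0.667 | 3.1 | 26.2 | 48.2 | 16.2 |
| 1.00 | 0.6 | 28.2 | 53.1 | 17.4 |
| 1.33 | 0.2 | 29.0 | 53.9 | 17.1 |
| 1.50 | 0.3 | 28.7 | 53.3 | 17.1 |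
| 2.00 | 0.4 | 28.5 | 53.4 | 17.4 |
| 2.50 | 0.2 | 29.3 | 53.6 | 17.6 |

(scatter of a reading: 0.3 percentage points)

- at 8.0 h, what has stopped the reaction, if anything has (it is still moving / forward and back rates have come level / all of the substrate has reacted)
- share of the substrate used up at 8.0 h
- target at 8.0 h, in percent of the substrate charged
- isomer of the product at 8.0 h, in percent of the substrate charged
- side product at 8.0 h, in percent of the substrate charged

- in percentages every species weighs as the substrate in it: one side product counts as two
- the numbers in the tables scatter by 0.3 percentage points (one standard deviation)
- steps that have been proposed: target <-> isomer of the product; substrate + target -> side product; substrate -> intermediate; intermediate -> target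
- the reaction counts as stopped when no species that holds the substrate changes by six tenths of a point or more over the second half of the time

Start with the substrate. Between the first two readings of Saturday's run, taken as first-order, it falls with a rate constant of

5.49 h⁻¹, a half-life of 0.126 h.

But a reading that small cannot tell zero from a remnant. The objection is computed away: 8.0 h holds 63.5 such half-lives, so I expect all of the substrate has reacted.

Next objection: the intermediate might still be feeding target. Saturday's columns miss 21.6% at 0.333 h, but at 2.50 h they add to 100.7%, so at that reading nothing measurable remains hidden.

Is the side product still creeping up? From 1.33 h to 2.50 h it rises 0.5 points, against 0.42 points of scatter on a difference of two readings. That is no proven rise, and its step needs substrate anyway.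

So one number carries this flask: the side-product ratio (a selectivity ratio), the side product over target plus isomer of the product, in fractions of the charge, as read at 2.50 h with the scatter of those readings:

B = 0.212

Side-product share = B/(1+B) = 17.5%

Of the proposed steps, substrate + target has two partners where substrate to intermediate has one, so my estimate is that, with the time and the rest held, B goes roughly with the charge.

The forecast gives all of the substrate has reacted, with 99.9% used up, target 28.9%, isomer of the product 53.5% and side product 17.4%, on the ground that “what ended the net reaction is substrate exhaustion”.

The flask gives all of the substrate has reacted, with 100% used up, target 28.7%, isomer of the product 53.8% and side product 17.5%.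

    target ⇌ isomer of the product (K = 1.87, k = 0.0102 s⁻¹)
    substrate + target → side product (k = 0.0353 L mol⁻¹ s⁻¹)
    substrate → intermediate (k = 0.00124 s⁻¹)
    intermediate → target (k = 0.00195 s⁻¹)

Target's half-life by turning into isomer of the product, forward rate alone, is 1.1 min, shorter than the 0.16 h by substrate + target with the other concentrations as charged. At 0.283 h the first of these, by its forward rate alone, uses target 32 times as fast as the second. The flask at 8.0 h ends with a ratio of 0.212 against the 0.212 read on Saturday.

Now take the neighbour flask with 0.060 M of substrate. Scaling by the charge gives

B = 0.364, side-product share 26.7%

The computed neighbour flask gives 25.4%, less than that estimate, with target 26.0% and isomer of the product 48.6%.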